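**Plan**
1. Numbering: skeleton atoms are counted along the target SMILES, leaving out the CO2H carbon, the carbonyl oxygens and the methyl groups on C9, C14 and C20. C1 is the methyl on C2, C2–C5 the chain, C6–C11 ring A (C11 spiro), O12 the lactone oxygen, C13 the lactone C=O, C14–C19 ring C (C15, C16 the diketone), then C20 and C21.
2. Retrosynthesis: cut C3–C4 (ring-closing metathesis, then saturation), return C17 to a trigonal diosphenol carbon and C16 to CH2, remove the C14 methyl, then cut C11–C19 together with O12–C13.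
3. Enabling feature: the oxygen-bearing spiro carbon C11 and the ring-fusion carbon C19 share one γ-lactone (C11–O12–C13–C14–C19) with C19 β to the carbonyl C13. This is the imprint of a ketone ketyl adding to a 2-substituted acrylate; the partners are ring A ketone 11 and ring C enoate 27.
4. Forward order: ring A (steps 1–9) and ring C with its side chain (steps 10–18) are built separately. Step 19 joins them and closes the lactone, steps 20–24 adjust ring C, and the 11-membered ring closes last (steps 25–26) before deprotection (step 27).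
5. Stereochemistry: C6 and C9 come from an (S)-4-silyloxycyclohexenone by anti alkylation and anti conjugate addition. C2 and C20 come from lipase desymmetrisation of a meso diol. A temporary C17 centre (aminocatalysis) steers C19; C11 and C19 arise in step 19 from the facial bias of both rings. C14 is set by cis-fused alkylation and C17 finally by protonation inside the macrocycle.

Key step: step 19

Remark: the target is taken as the drawn 1,2-diketone; such diones can equilibrate with the C16 enol, and the last step delivers whatever tautomer ratio the compound itself adopts.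

**Fragment 1 (ring A ketone)**

Step 1
Reactants: 1 1,4-dioxaspiro[4.5]dec-6-en-8-one
Product: 2 (8S)-1,4-dioxaspiro[4.5]dec-6-en-8-ol
Conditions: RuCl(p-cymene)[(S,S)-TsDPEN] (1 mol%), KOH (2 mol%), i-PrOH, 25 °C
Reagents that add atoms: none
Why: Asymmetric transfer hydrogenation (Noyori type) reduces the enone carbonyl 1,2-selectively through the Ru–H/N–H transition state, the alkene taking the place of the aryl group of aryl ketones, so the (S,S)-ligand is expected to give the (S)-carbinol that later fixes both ring A centres.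

Step 2
Reactants: 2 (8S)-1,4-dioxaspiro[4.5]dec-6-en-8-ol
Product: 3 tert-butyl(dimethyl)[(8S)-1,4-dioxaspiro[4.5]dec-6-en-8-yloxy]silane
Conditions: t-BuMe2SiCl, imidazole, DMF, 0 °C → rt
Reagents that add atoms: tert-butyldimethylsilyl chloride, CC(C)(C)[Si](C)(C)Cl
Why: Imidazole-mediated silylation of a secondary allylic alcohol, which leaves the stereocentre untouched.

Step 3
Reactants: 3 tert-butyl(dimethyl)[(8S)-1,4-dioxaspiro[4.5]dec-6-en-8-yloxy]silane
Product: 4 (4S)-4-[(tert-butyldimethylsilyl)oxy]cyclohex-2-en-1-one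
Conditions: pyridinium p-toluenesulfonate (cat.), acetone/H2O (10:1), 50 °C
Reagents that add atoms: water, O
Why: Acid-catalysed hydrolysis of the allylic ketal unmasks the enone under conditions that a secondary silyl ether and the γ-stereocentre should tolerate.

Step 4
Reactants: 4 (4S)-4-[(tert-butyldimethylsilyl)oxy]cyclohex-2-en-1-one
Product: 5 (4S,6S)-4-[(tert-butyldimethylsilyl)oxy]-6-methylcyclohex-2-en-1-one
Conditions: LiN(iPr)2, THF, –78 °C; MeI, –78 → –40 °C
Reagents that add atoms: iodomethane, CI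
Why: Kinetic α'-deprotonation gives the cross-conjugated enolate, which is methylated (enolate alkylation) on the face opposite the pseudo-axial silyloxy group, setting the future C9 trans to the oxygen.

Step 5
Reactants: 5 (4S,6S)-4-[(tert-butyldimethylsilyl)oxy]-6-methylcyclohex-2-en-1-one
Product: 6 (3S,4S,6S)-4-[(tert-butyldimethylsilyl)oxy]-6-methyl-3-(prop-2-en-1-yl)-1-[(trimethylsilyl)oxy]cyclohex-1-ene
Conditions: CH2=CHCH2MgBr, CuBr·SMe2, LiCl, Me3SiCl, THF, –78 °C; Et3N/pentane work-up
Reagents that add atoms: allylmagnesium bromide, C=CC[Mg]Br; chlorotrimethylsilane, C[Si](C)(C)Cl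
Why: Copper-mediated, silyl-chloride-accelerated conjugate addition delivers the allyl group axially and anti to the neighbouring silyloxy group, which sets the future C6 cis to the methyl group and traps the enolate regiospecifically as its silyl enol ether.

Step 6
Reactants: 6 (3S,4S,6S)-4-[(tert-butyldimethylsilyl)oxy]-6-methyl-3-(prop-2-en-1-yl)-1-[(trimethylsilyl)oxy]cyclohex-1-ene
Product: 8 (3S,4S,6S)-4-[(tert-butyldimethylsilyl)oxy]-6-methyl-3-(prop-2-en-1-yl)cyclohex-1-en-1-yl trifluoromethanesulfonate, via lithium enolate 7 (not isolated)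
Conditions: MeLi, THF, 0 °C; PhNTf2, –78 °C → rt
Reagents that add atoms: N-phenylbis(trifluoromethanesulfonimide), O=S(=O)(N(c1ccccc1)S(=O)(=O)C(F)(F)F)C(F)(F)F
Why: MeLi cleaves the O–SiMe3 bond to the regiodefined lithium enolate, which is O-sulfonylated (enol triflate formation) without enolising towards the methyl-bearing centre.

Step 7
Reactants: 8 (3S,4S,6S)-4-[(tert-butyldimethylsilyl)oxy]-6-methyl-3-(prop-2-en-1-yl)cyclohex-1-en-1-yl trifluoromethanesulfonate
Product: 9 4-methoxybenzyl (3S,4S,6S)-4-[(tert-butyldimethylsilyl)oxy]-6-methyl-3-(prop-2-en-1-yl)cyclohex-1-ene-1-carboxylate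
Conditions: Pd(OAc)2 (5 mol%), PPh3 (10 mol%), CO (1 atm), 4-MeOC6H4CH2OH, Et3N, DMF, 50 °C
Reagents that add atoms: carbon monoxide, [C-]#[O+]; 4-methoxybenzyl alcohol, COc1ccc(CO)cc1
Why: Palladium-catalysed alkoxycarbonylation of an enol triflate (oxidative addition of zerovalent palladium, CO insertion, alcoholysis of the acyl–palladium species) installs the acid-labile ester that survives all later steps.

Step 8
Reactants: 9 4-methoxybenzyl (3S,4S,6S)-4-[(tert-butyldimethylsilyl)oxy]-6-methyl-3-(prop-2-en-1-yl)cyclohex-1-ene-1-carboxylate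
Product: 10 4-methoxybenzyl (3S,4S,6S)-4-hydroxy-6-methyl-3-(prop-2-en-1-yl)cyclohex-1-ene-1-carboxylate
Conditions: HF·pyridine, THF/pyridine, 0 °C → rt
Reagents that add atoms: none
Why: Fluoride-mediated desilylation under buffered conditions leaves the ester and both alkenes untouched.

Step 9
Reactants: 10 4-methoxybenzyl (3S,4S,6S)-4-hydroxy-6-methyl-3-(prop-2-en-1-yl)cyclohex-1-ene-1-carboxylate
Product: 11 4-methoxybenzyl (3S,6S)-6-methyl-4-oxo-3-(prop-2-en-1-yl)cyclohex-1-ene-1-carboxylate
Conditions: Dess–Martin periodinane, NaHCO3, CH2Cl2, 0 °C; used at once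
Reagents that add atoms: none
Why: Dess–Martin oxidation under buffered, non-basic conditions should give the β,γ-unsaturated ketone without epimerising the doubly activated C3–H or moving the double bond into conjugation.

**Fragment 2 (ring C enoate)**

Step 10
Reactants: 12 cis-2,4-dimethylglutaric anhydride
Product: 13 (2R,4S)-2,4-dimethylpentane-1,5-diol (meso)
Conditions: LiAlH4, THF, 0 °C → reflux
Reagents that add atoms: none
Why: Hydride reduction of the cyclic anhydride gives the diol with the syn (meso) relationship of the two methyl-bearing carbons retained.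

Step 11
Reactants: 13 (2R,4S)-2,4-dimethylpentane-1,5-diol
Product: 14 (2S,4R)-5-hydroxy-2,4-dimethylpentyl acetate
Conditions: lipase from Pseudomonas fluorescens (Amano AK), vinyl acetate, THF, 25 °C
Reagents that add atoms: vinyl acetate, C=COC(C)=O
Why: Lipase-catalysed enantiotopos-selective transesterification (desymmetrisation of a meso diol) is expected to acetylate the hydroxymethyl arm on the (S)-configured carbon, which fixes the future C2 and C20 in one operation.

Step 12
Reactants: 14 (2S,4R)-5-hydroxy-2,4-dimethylpentyl acetate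
Product: 16 (2S,4R,5E)-2,4-dimethyl-7-oxohept-5-en-1-yl acetate, via aldehyde 15 (not isolated)
Conditions: 2,2,6,6-tetramethylpiperidin-1-oxyl (10 mol%), PhI(OAc)2, CH2Cl2, 25 °C; then Ph3P=CHCHO, 40 °C
Reagents that add atoms: (triphenylphosphoranylidene)acetaldehyde, O=CC=P(c1ccccc1)(c1ccccc1)c1ccccc1
Why: Nitroxyl-catalysed alcohol oxidation followed in the same flask by Wittig olefination with the stabilised ylide gives the (E)-enal under neutral conditions that should not epimerise the α-methyl aldehyde.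

Step 13
Reactants: 16 (2S,4R,5E)-2,4-dimethyl-7-oxohept-5-en-1-yl acetate; 17 tert-butyl 3-oxobutanoate
Product: 20 (2S,4R)-2-methyl-4-[(1R)-5-oxocyclohex-3-en-1-yl]pentyl acetate, via Michael adduct 18 (not isolated), via cyclohexenone tert-butyl ester 19 (not isolated)
Conditions: (S)-2-{bis[3,5-bis(trifluoromethyl)phenyl][(trimethylsilyl)oxy]methyl}pyrrolidine (10 mol%), neat, 25 °C; then TsOH·H2O (20 mol%), toluene, 80 °C
Reagents that add atoms: none
Why: Iminium-ion-catalysed Michael addition of the β-keto ester, on the enal face opposite the silyloxydiarylmethyl group of the (S)-catalyst, sets C17, and acid then effects intramolecular aldol condensation, loss of isobutene and decarboxylation (organocatalytic Michael/aldol cyclohexenone annulation).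

Step 14
Reactants: 20 (2S,4R)-2-methyl-4-[(1R)-5-oxocyclohex-3-en-1-yl]pentyl acetate
Product: 21 (2S,4R)-4-[(1R)-4-iodo-5-oxocyclohex-3-en-1-yl]-2-methylpentyl acetate
Conditions: I2, pyridine/CH2Cl2 (1:1), 0 °C → rt
Reagents that add atoms: iodine, II
Why: α-Iodination of the enone by pyridine-mediated conjugate addition, iodination of the enolate and elimination.

Step 15
Reactants: 21 (2S,4R)-4-[(1R)-4-iodo-5-oxocyclohex-3-en-1-yl]-2-methylpentyl acetate
Product: 22 (2S,4R)-4-[(9R)-6-iodo-1,4-dioxaspiro[4.5]dec-6-en-9-yl]-2-methylpentyl acetate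
Conditions: HOCH2CH2OH, TsOH·H2O (cat.), benzene, reflux (Dean–Stark)
Reagents that add atoms: ethane-1,2-diol, OCCO
Why: Acid-catalysed ketalisation with azeotropic removal of water, which α-halo enones undergo without migration of the double bond.

Step 16
Reactants: 22 (2S,4R)-4-[(9R)-6-iodo-1,4-dioxaspiro[4.5]dec-6-en-9-yl]-2-methylpentyl acetate
Product: 23 (2S,4R)-4-[(9R)-6-iodo-1,4-dioxaspiro[4.5]dec-6-en-9-yl]-2-methylpentan-1-ol
Conditions: K2CO3 (cat.), MeOH, 25 °C
Reagents that add atoms: none
Why: Base-catalysed transesterification removes the acetate while the vinyl iodide and the ketal are inert.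

Step 17
Reactants: 23 (2S,4R)-4-[(9R)-6-iodo-1,4-dioxaspiro[4.5]dec-6-en-9-yl]-2-methylpentan-1-ol
Product: 25 (9R)-6-iodo-9-[(2R,4S)-4-methylhex-5-en-2-yl]-1,4-dioxaspiro[4.5]dec-6-ene, via aldehyde 24 (not isolated)
Conditions: Dess–Martin periodinane, NaHCO3, CH2Cl2, 0 °C; then Ph3PCH3Br, KN(SiMe3)2, THF, –78 → 0 °C
Reagents that add atoms: methyltriphenylphosphonium bromide, C[P+](c1ccccc1)(c1ccccc1)c1ccccc1.[Br-]
Why: Dess–Martin oxidation and Wittig methylenation with the non-stabilised ylide at low temperature, which should be faster than epimerisation of the α-methyl aldehyde.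

Step 18
Reactants: 25 (9R)-6-iodo-9-[(2R,4S)-4-methylhex-5-en-2-yl]-1,4-dioxaspiro[4.5]dec-6-ene
Product: 27 methyl (9R)-9-[(2R,4S)-4-methylhex-5-en-2-yl]-1,4-dioxaspiro[4.5]dec-6-ene-6-carboxylate, via vinyllithium 26 (not isolated)
Conditions: n-BuLi, THF, –78 °C; then added to ClCO2Me, THF, –78 °C
Reagents that add atoms: methyl chloroformate, COC(=O)Cl
Why: Iodine–lithium exchange gives the ketal-masked α-keto vinyl anion, which is acylated by the chloroformate (inverse addition) to the enoate.

**Coupling and completion**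

Step 19
Reactants: 11 ring A ketone (fragment 1); 27 ring C enoate (fragment 2)
Product: 29 spirolactone ketal (C15 dioxolane; C14-H cis to C19-H; 17-epi), via hydroxy ester 28 (not isolated)
Conditions: SmI2 (2.5 equiv), t-BuOH (2 equiv), THF/HMPA, –78 → 0 °C; 11 added slowly to SmI2 and 27 (2 equiv)
Reagents that add atoms: none
Why: Divalent samarium transfers one electron to the ketone of 11 to give a trivalent-samarium ketyl whose carbon C11 adds to the β-carbon C19 of 27 inside a chelate linking the ketyl oxygen and the ester carbonyl, and a second electron and protonation by t-BuOH turn the α-ester radical into the C14–H ester. The closest known reaction type is the SmI2-mediated reductive coupling of ketones with α,β-unsaturated esters to γ-lactones. The γ-lactone closes when the tertiary samarium alkoxide O12 attacks the methyl ester C13 (5-exo-trig acyl substitution with loss of methoxide). C11 is set by the adjacent C6 allyl group (bond formation on the opposite face of ring A), C19 by the C17 side chain of the half-chair enoate (axial attack anti to it, hence the deliberately epimeric C17), and C14 by the preference for the cis-fused lactone. The step needs cross-coupling to win over pinacol formation, simple reduction and addition to the ring A enoate, which slow addition of 11 to excess 27 and the less hindered C19 (next to a CH2) should secure, and it needs the β,γ-unsaturated ketone to survive, which the neutral, fast electron transfer allows.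

Step 20
Reactants: 29 spirolactone ketal
Product: 30 β-keto lactone (C15 ketone, C14–H)
Conditions: TsOH·H2O (0.2 equiv), acetone/H2O (10:1), 45 °C
Reagents that add atoms: water, O
Why: Acid-catalysed ketal hydrolysis unmasks the C15 ketone under conditions the 4-methoxybenzyl ester and the lactone should tolerate.

Step 21
Reactants: 30 β-keto lactone
Product: 31 C14-methyl β-keto lactone
Conditions: K2CO3, MeI, acetone, 25 °C
Reagents that add atoms: iodomethane, CI
Why: C-Alkylation of the β-keto lactone enolate places the methyl group on the ring-fusion carbon cis to C19–H, because only the cis-fused bicycle forms readily, which sets C14.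

Step 22
Reactants: 31 C14-methyl β-keto lactone
Product: 32 C16-hydroxy ketone (C16 epimers)
Conditions: KN(SiMe3)2, THF, –78 °C; 2-(phenylsulfonyl)-3-phenyloxaziridine, –78 °C
Reagents that add atoms: 2-(phenylsulfonyl)-3-phenyloxaziridine, O=S(=O)(N1OC1c1ccccc1)c1ccccc1
Why: Kinetic deprotonation at C16, the only enolisable position of the C15 ketone, and oxygen transfer from the Davis oxaziridine (enolate hydroxylation) give the ketol, whose C16 configuration is irrelevant.

Step 23
Reactants: 32 C16-hydroxy ketone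
Product: 33 diosphenol (C15 ketone, C16 enol, C16=C17)
Conditions: Dess–Martin periodinane, CH2Cl2, 25 °C
Reagents that add atoms: none
Why: Dess–Martin oxidation of the ketol gives the 1,2-dione, which can enolise only towards C17 (C14 is quaternary) and thereby erases the unwanted C17 configuration.

Step 24
Reactants: 33 diosphenol
Product: 34 diosphenol tert-butyldimethylsilyl ether
Conditions: t-BuMe2SiOTf, Et3N, CH2Cl2, –78 → 0 °C
Reagents that add atoms: tert-butyldimethylsilyl trifluoromethanesulfonate, CC(C)(C)[Si](C)(C)OS(=O)(=O)C(F)(F)F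
Why: O-Silylation of the diosphenol (soft enolisation–silylation of any remaining diketone) holds C17 trigonal for the ring closure.

Step 25
Reactants: 34 diosphenol tert-butyldimethylsilyl ether
Product: 35 macrocyclic triene (11-membered ring closed at C3=C4, E/Z)
Conditions: second-generation Grubbs catalyst RuCl2(=CHPh)(H2IMes)(PCy3) (10 mol%), toluene (1 mM), 80 °C
Reagents that add atoms: none
Why: Ring-closing olefin metathesis between the two monosubstituted alkenes at high dilution forms the 11-membered ring with loss of ethene, while the trisubstituted enoate and the tetrasubstituted enol ether do not take part.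

Step 26
Reactants: 35 macrocyclic triene
Product: 36 macrocycle with saturated C3–C4
Conditions: 2-nitrobenzenesulfonohydrazide, Et3N, CH2Cl2, 25 °C
Reagents that add atoms: none
Why: Diimide generated from the sulfonyl hydrazide reduces the disubstituted C3=C4 bond by concerted syn hydrogen transfer and leaves the trisubstituted enoate and the tetrasubstituted enol ether untouched.

Step 27
Reactants: 36 macrocycle with saturated C3–C4
Product: 37 target compound CNP0115928.1
Conditions: CF3CO2H/CH2Cl2 (1:4), anisole, H2O (trace), 0 °C → rt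
Reagents that add atoms: none
Why: Acidolysis cleaves the 4-methoxybenzyl ester (cation trapped by anisole) and protonates the silyl enol ether at C17; the bridged bicycle should favour the C17–C20 bond on the ring C face that carries C11, and the centre stays epimerisable through the C16 enol, so the thermodynamically preferred target configuration should result.

**Compound list**
1 | 1,4-dioxaspiro[4.5]dec-6-en-8-one | O=C1C=CC2(CC1)OCCO2 | starting material
2 | (8S)-1,4-dioxaspiro[4.5]dec-6-en-8-ol | O[C@@H]1C=CC2(CC1)OCCO2 | intermediate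
3 | tert-butyl(dimethyl)[(8S)-1,4-dioxaspiro[4.5]dec-6-en-8-yloxy]silane | CC(C)(C)[Si](C)(C)O[C@@H]1C=CC2(CC1)OCCO2 | intermediate
4 | (4S)-4-[(tert-butyldimethylsilyl)oxy]cyclohex-2-en-1-one | O=C1C=C[C@@H](O[Si](C)(C)C(C)(C)C)CC1 | intermediate
5 | (4S,6S)-4-[(tert-butyldimethylsilyl)oxy]-6-methylcyclohex-2-en-1-one (methyl trans to the silyloxy group) | O=C1C=C[C@@H](O[Si](C)(C)C(C)(C)C)C[C@@H]1C | intermediate
6 | (3S,4S,6S)-4-[(tert-butyldimethylsilyl)oxy]-6-methyl-3-(prop-2-en-1-yl)-1-[(trimethylsilyl)oxy]cyclohex-1-ene | C[Si](C)(C)OC1=C[C@H](CC=C)[C@@H](O[Si](C)(C)C(C)(C)C)C[C@@H]1C | intermediate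
7 | lithium (3S,4S,6S)-4-[(tert-butyldimethylsilyl)oxy]-6-methyl-3-(prop-2-en-1-yl)cyclohex-1-en-1-olate | [Li]OC1=C[C@H](CC=C)[C@@H](O[Si](C)(C)C(C)(C)C)C[C@@H]1C | intermediate
8 | (3S,4S,6S)-4-[(tert-butyldimethylsilyl)oxy]-6-methyl-3-(prop-2-en-1-yl)cyclohex-1-en-1-yl trifluoromethanesulfonate | O=S(=O)(OC1=C[C@H](CC=C)[C@@H](O[Si](C)(C)C(C)(C)C)C[C@@H]1C)C(F)(F)F | intermediate
9 | 4-methoxybenzyl (3S,4S,6S)-4-[(tert-butyldimethylsilyl)oxy]-6-methyl-3-(prop-2-en-1-yl)cyclohex-1-ene-1-carboxylate | C=CC[C@H]1C=C(C(=O)OCc2ccc(OC)cc2)[C@@H](C)C[C@@H]1O[Si](C)(C)C(C)(C)C | intermediate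
10 | 4-methoxybenzyl (3S,4S,6S)-4-hydroxy-6-methyl-3-(prop-2-en-1-yl)cyclohex-1-ene-1-carboxylate | C=CC[C@H]1C=C(C(=O)OCc2ccc(OC)cc2)[C@@H](C)C[C@@H]1O | intermediate
11 | 4-methoxybenzyl (3S,6S)-6-methyl-4-oxo-3-(prop-2-en-1-yl)cyclohex-1-ene-1-carboxylate (ring A ketone, fragment 1; allyl and methyl cis) | C=CC[C@H]1C=C(C(=O)OCc2ccc(OC)cc2)[C@@H](C)CC1=O | intermediate
12 | cis-2,4-dimethylglutaric anhydride, (3R,5S)-3,5-dimethyloxane-2,6-dione | C[C@H]1C[C@@H](C)C(=O)OC1=O | starting material
13 | (2R,4S)-2,4-dimethylpentane-1,5-diol (meso) | OC[C@H](C)C[C@H](C)CO | intermediate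
14 | (2S,4R)-5-hydroxy-2,4-dimethylpentyl acetate | OC[C@H](C)C[C@H](C)COC(C)=O | intermediate
15 | (2S,4R)-2,4-dimethyl-5-oxopentyl acetate | O=C[C@H](C)C[C@H](C)COC(C)=O | intermediate
16 | (2S,4R,5E)-2,4-dimethyl-7-oxohept-5-en-1-yl acetate | O=C/C=C/[C@H](C)C[C@H](C)COC(C)=O | intermediate
17 | tert-butyl 3-oxobutanoate | CC(=O)CC(=O)OC(C)(C)C | starting material
18 | tert-butyl (3S,4R,6S)-7-acetoxy-2-acetyl-4,6-dimethyl-3-(2-oxoethyl)heptanoate (C2 epimers) | CC(=O)C(C(=O)OC(C)(C)C)[C@@H](CC=O)[C@H](C)C[C@H](C)COC(C)=O | intermediate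
19 | tert-butyl (6S)-6-[(2R,4S)-5-acetoxy-4-methylpentan-2-yl]-2-oxocyclohex-3-ene-1-carboxylate (C1 epimers) | CC(C)(C)OC(=O)C1C(=O)C=CC[C@H]1[C@H](C)C[C@H](C)COC(C)=O | intermediate
20 | (2S,4R)-2-methyl-4-[(1R)-5-oxocyclohex-3-en-1-yl]pentyl acetate | O=C1C=CC[C@H](C1)[C@H](C)C[C@H](C)COC(C)=O | intermediate
21 | (2S,4R)-4-[(1R)-4-iodo-5-oxocyclohex-3-en-1-yl]-2-methylpentyl acetate | O=C1C(I)=CC[C@H](C1)[C@H](C)C[C@H](C)COC(C)=O | intermediate
22 | (2S,4R)-4-[(9R)-6-iodo-1,4-dioxaspiro[4.5]dec-6-en-9-yl]-2-methylpentyl acetate | IC1=CC[C@H](CC12OCCO2)[C@H](C)C[C@H](C)COC(C)=O | intermediate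
23 | (2S,4R)-4-[(9R)-6-iodo-1,4-dioxaspiro[4.5]dec-6-en-9-yl]-2-methylpentan-1-ol | IC1=CC[C@H](CC12OCCO2)[C@H](C)C[C@H](C)CO | intermediate
24 | (2S,4R)-4-[(9R)-6-iodo-1,4-dioxaspiro[4.5]dec-6-en-9-yl]-2-methylpentanal | IC1=CC[C@H](CC12OCCO2)[C@H](C)C[C@H](C)C=O | intermediate
25 | (9R)-6-iodo-9-[(2R,4S)-4-methylhex-5-en-2-yl]-1,4-dioxaspiro[4.5]dec-6-ene | IC1=CC[C@H](CC12OCCO2)[C@H](C)C[C@H](C)C=C | intermediate
26 | (9R)-6-lithio-9-[(2R,4S)-4-methylhex-5-en-2-yl]-1,4-dioxaspiro[4.5]dec-6-ene | [Li]C1=CC[C@H](CC12OCCO2)[C@H](C)C[C@H](C)C=C | intermediate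
27 | methyl (9R)-9-[(2R,4S)-4-methylhex-5-en-2-yl]-1,4-dioxaspiro[4.5]dec-6-ene-6-carboxylate (ring C enoate, fragment 2) | COC(=O)C1=CC[C@H](CC12OCCO2)[C@H](C)C[C@H](C)C=C | intermediate
28 | γ-hydroxy ester: C11 tertiary alcohol of ring A bonded to C19; methyl ester on C14, dioxolane at C15 (C14 epimers) | C=CC[C@H]1C=C(C(=O)OCc2ccc(OC)cc2)[C@@H](C)C[C@]1(O)[C@@H]1C[C@H](CC2(OCCO2)C1C(=O)OC)[C@H](C)C[C@H](C)C=C | intermediate
29 | spirolactone ketal: γ-lactone C11–O12–C13(=O)–C14H–C19, spiro at C11 and cis-fused to ring C; C15 dioxolane; 4-methoxybenzyl ester at C8; allyl on C6; side chain on C17 trans to C11 (17-epi); C2, C6, C9, C11, C19, C20 as in the target | C=CC[C@H]1C=C(C(=O)OCc3ccc(OC)cc3)[C@@H](C)C[C@@]12OC(=O)[C@H]1C3(OCCO3)C[C@@H](C[C@H]12)[C@H](C)C[C@H](C)C=C | intermediate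
30 | β-keto lactone: as 29 with a C15 ketone | C=CC[C@H]1C=C(C(=O)OCc3ccc(OC)cc3)[C@@H](C)C[C@@]12OC(=O)[C@H]1C(=O)C[C@@H](C[C@H]12)[C@H](C)C[C@H](C)C=C | intermediate
31 | C14-methyl β-keto lactone (methyl cis to C19–H, C14 as in the target) | C=CC[C@H]1C=C(C(=O)OCc3ccc(OC)cc3)[C@@H](C)C[C@@]12OC(=O)[C@@]1(C)C(=O)C[C@@H](C[C@H]12)[C@H](C)C[C@H](C)C=C | intermediate
32 | C16-hydroxy ketone (C16 epimers) | C=CC[C@H]1C=C(C(=O)OCc3ccc(OC)cc3)[C@@H](C)C[C@@]12OC(=O)[C@@]1(C)C(=O)C(O)[C@@H](C[C@H]12)[C@H](C)C[C@H](C)C=C | intermediate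
33 | diosphenol: C15 ketone, C16 enol OH, C16=C17 | C=CC[C@H]1C=C(C(=O)OCc3ccc(OC)cc3)[C@@H](C)C[C@@]12OC(=O)[C@@]1(C)C(=O)C(O)=C(C[C@H]12)[C@H](C)C[C@H](C)C=C | intermediate
34 | diosphenol tert-butyldimethylsilyl ether | C=CC[C@H]1C=C(C(=O)OCc3ccc(OC)cc3)[C@@H](C)C[C@@]12OC(=O)[C@@]1(C)C(=O)C(O[Si](C)(C)C(C)(C)C)=C(C[C@H]12)[C@H](C)C[C@H](C)C=C | intermediate
35 | macrocyclic triene: 11-membered ring closed at C3=C4 (E/Z), silyl enol ether and 4-methoxybenzyl ester retained | C[C@@H]1C=CC[C@H]2C=C(C(=O)OCc4ccc(OC)cc4)[C@@H](C)C[C@@]23OC(=O)[C@@]2(C)C(=O)C(O[Si](C)(C)C(C)(C)C)=C(C[C@H]23)[C@H](C)C1 | intermediate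
36 | macrocycle with saturated C3–C4 | C[C@@H]1CCC[C@H]2C=C(C(=O)OCc4ccc(OC)cc4)[C@@H](C)C[C@@]23OC(=O)[C@@]2(C)C(=O)C(O[Si](C)(C)C(C)(C)C)=C(C[C@H]23)[C@H](C)C1 | intermediate
37 | CNP0115928.1 | C[C@@H]1CCC[C@H]2C=C(C(=O)O)[C@@H](C)C[C@@]23OC(=O)[C@@]2(C)C(=O)C(=O)[C@H](C[C@H]23)[C@H](C)C1 | target

**Totals**
Total steps: 27 (9 for fragment 1, 9 for fragment 2, the coupling, 8 after it).
Longest linear sequence: 18 steps (steps 1–9 or 10–18, then 19–27).

**Steps most likely to fail**

1. Step 19. The ketyl may be reduced further or dimerise faster than it adds to the hindered, α,β-disubstituted ring C enoate, and the two facial preferences may not reinforce each other. The fallback couples 11 with an acyclic, β-monosubstituted enoate and closes ring C afterwards. It sets out from enal 16.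
 - Conjugate addition of dimethyl malonate under the aminocatalysis of step 13 would give dimethyl 2-[(3S,4R,6S)-7-acetoxy-4,6-dimethyl-1-oxoheptan-3-yl]propanedioate F1.
 - Wittig olefination with Ph3P=CHCO2Me would give the (E)-enoate triester F2, and dealkoxycarbonylation (LiCl, wet DMSO, heat) the diester acetate F3.
 - Methanolysis (K2CO3, MeOH) would give the alcohol F4, Dess–Martin oxidation the aldehyde F5, and methylenation with Ph3P=CH2 the diene diester F6.
 - SmI2-mediated coupling of 11 with F6 under the conditions of step 19 would give the spirolactone ester F7.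
 - Dieckmann-type cyclisation of the lactone enolate onto the remaining methyl ester (LiN(SiMe3)2, THF, –78 → 0 °C) would close ring C and come back to the route at β-keto lactone 30.
 - C19 would then rest on the chelated transition state alone, with diastereomers to be separated at F7.

2. Step 25. Oligomerisation by cross-metathesis may outrun closure of the bridged 11-membered ring, whose trigonal bridgehead C17 adds strain. The fallback closes the ring before the enol is fixed, so that a tetrahedral, epimerisable C17 can adapt to the ring. It sets out from diosphenol 33, whose keto tautomers interconvert through the enol; the C17 epimer with both chains on one face of ring C can then be the one that cyclises.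
 - Metathesis with the same catalyst at high dilution would give the macrocyclic diketone 4-methoxybenzyl ester with C3=C4 F8.
 - Diimide reduction would give the saturated macrocyclic diketone 4-methoxybenzyl ester F9.
 - Acidolysis of the ester as in step 27 comes back to the route at target 37.

3. Step 13. The secondary amine may epimerise C20 through a dienamine, or the γ-branched enal may react sluggishly with eroded facial control. The fallback sets C17 with a covalently bound oxazolidinone auxiliary and organocopper chemistry. It sets out from aldehyde 15, generated as in step 12.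
 - Horner–Wadsworth–Emmons reaction with (4S)-4-benzyl-3-[(diethoxyphosphoryl)acetyl]-1,3-oxazolidin-2-one (LiCl, i-Pr2NEt, MeCN) would give (4S)-4-benzyl-3-[(2E,4R,6S)-7-acetoxy-4,6-dimethylhept-2-enoyl]-1,3-oxazolidin-2-one F10.
 - Conjugate addition of CH2=C(CH3)CH2MgCl with CuBr·SMe2, anti to the benzyl group of the chelated imide, would give the 2-methylallyl adduct F11.
 - NaBH4 in wet THF would release the auxiliary and give the primary alcohol F12.
 - Ozonolysis (O3, then PPh3) would give the hydroxy ketone F13, and Dess–Martin oxidation the keto aldehyde F14.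
 - Intramolecular aldol condensation (TsOH, benzene, reflux) comes back to the route at enone 20.

**Further compounds**
F1 | step 19 | dimethyl 2-[(3S,4R,6S)-7-acetoxy-4,6-dimethyl-1-oxoheptan-3-yl]propanedioate | O=CC[C@H](C(C(=O)OC)C(=O)OC)[C@H](C)C[C@H](C)COC(C)=O
F2 | step 19 | methyl (2E,5S,6R,8S)-9-acetoxy-5-[bis(methoxycarbonyl)methyl]-6,8-dimethylnon-2-enoate | COC(=O)/C=C/C[C@H](C(C(=O)OC)C(=O)OC)[C@H](C)C[C@H](C)COC(C)=O
F3 | step 19 | dimethyl (2E,5R)-5-[(2R,4S)-5-acetoxy-4-methylpentan-2-yl]hept-2-enedioate | COC(=O)/C=C/C[C@H](CC(=O)OC)[C@H](C)C[C@H](C)COC(C)=O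
F4 | step 19 | dimethyl (2E,5R)-5-[(2R,4S)-5-hydroxy-4-methylpentan-2-yl]hept-2-enedioate | COC(=O)/C=C/C[C@H](CC(=O)OC)[C@H](C)C[C@H](C)CO
F5 | step 19 | dimethyl (2E,5R)-5-[(2R,4S)-4-methyl-5-oxopentan-2-yl]hept-2-enedioate | COC(=O)/C=C/C[C@H](CC(=O)OC)[C@H](C)C[C@H](C)C=O
F6 | step 19 | dimethyl (2E,5R)-5-[(2R,4S)-4-methylhex-5-en-2-yl]hept-2-enedioate | COC(=O)/C=C/C[C@H](CC(=O)OC)[C@H](C)C[C@H](C)C=C
F7 | step 19 | spirolactone ester with ring C still open (γ-lactone C11–O12–C13(=O)–C14H2–C19; methyl ester at C15) | C=CC[C@H]1C=C(C(=O)OCc3ccc(OC)cc3)[C@@H](C)C[C@@]12OC(=O)C[C@H]2C[C@H](CC(=O)OC)[C@H](C)C[C@H](C)C=C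
F8 | step 25 | macrocyclic diketone 4-methoxybenzyl ester with C3=C4 (E/Z) | C[C@@H]1C=CC[C@H]2C=C(C(=O)OCc4ccc(OC)cc4)[C@@H](C)C[C@@]23OC(=O)[C@@]2(C)C(=O)C(=O)[C@H](C[C@H]23)[C@H](C)C1
F9 | step 25 | saturated macrocyclic diketone 4-methoxybenzyl ester (ester of the target) | C[C@@H]1CCC[C@H]2C=C(C(=O)OCc4ccc(OC)cc4)[C@@H](C)C[C@@]23OC(=O)[C@@]2(C)C(=O)C(=O)[C@H](C[C@H]23)[C@H](C)C1
F10 | step 13 | (4S)-4-benzyl-3-[(2E,4R,6S)-7-acetoxy-4,6-dimethylhept-2-enoyl]-1,3-oxazolidin-2-one | O=C(/C=C/[C@H](C)C[C@H](C)COC(C)=O)N1[C@@H](Cc2ccccc2)COC1=O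
F11 | step 13 | (4S)-4-benzyl-3-[(3S,4R,6S)-7-acetoxy-4,6-dimethyl-3-(2-methylprop-2-en-1-yl)heptanoyl]-1,3-oxazolidin-2-one | O=C(C[C@H](CC(C)=C)[C@H](C)C[C@H](C)COC(C)=O)N1[C@@H](Cc2ccccc2)COC1=O
F12 | step 13 | (2S,4R,5S)-5-(2-hydroxyethyl)-2,4,7-trimethyloct-7-en-1-yl acetate | OCC[C@H](CC(C)=C)[C@H](C)C[C@H](C)COC(C)=O
F13 | step 13 | (2S,4R,5R)-5-(2-hydroxyethyl)-2,4-dimethyl-7-oxooctyl acetate | OCC[C@H](CC(C)=O)[C@H](C)C[C@H](C)COC(C)=O
F14 | step 13 | (2S,4R,5R)-2,4-dimethyl-7-oxo-5-(2-oxoethyl)octyl acetate | O=CC[C@H](CC(C)=O)[C@H](C)C[C@H](C)COC(C)=O
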